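The route disconnects ring A (the benzoate ring) at two bonds at once: the C6–O diaryl ether bond and the C1–CO2Me bond. Because C2 (OH), C1 (ester carbon) and C6 (aryloxy oxygen) of ring A are neighbours, ring A can be read as a 3-alkoxybenzyne that took up an oxygen nucleophile at one end of its triple bond and a carbon electrophile at the other. The key step unites a ring B phenoxide, this aryne and CO2 in one flask and closes no ring. Its precursors are an ortho-silyl aryl triflate from mono-MOM orcinol and the proton-free potassium salt of the ring B phenol, its benzylic alcohol masked as a TIPS ether.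

Key step: step 10

Remark: electrophilic bromination of mono-MOM orcinol would go para to an oxygen and not to C2 between the two oxygens, so silicon is placed at C2 by directed ortho-metalation of a carbamate; the phenol enters the key step as its preformed potassium salt because any O–H would protonate the aryl anion; the target has no stereocentre.

Step 1
Reactants: 1 orcinol (5-methylbenzene-1,3-diol)
Product: 2 3-(methoxymethoxy)-5-methylphenol
Conditions: NaH (1.0 equiv), MOMCl (1.0 equiv), DMF, 0 °C → rt
Reagents that add atoms: chloromethyl methyl ether, COCCl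
Why: Williamson-type O-alkylation of the monosodium phenoxide with one equivalent of the chloromethyl ether should give the mono-MOM ether, which chromatography separates from the bis-ether and from recoverable orcinol.

Step 2
Reactants: 2 3-(methoxymethoxy)-5-methylphenol
Product: 3 3-(methoxymethoxy)-5-methylphenyl N-(propan-2-yl)carbamate
Conditions: i-PrNCO, Et3N (cat.), CH2Cl2, rt
Reagents that add atoms: isopropyl isocyanate, CC(C)N=C=O
Why: Amine-catalysed addition of the phenol to the isocyanate (carbamoylation) installs a strong ortho-directing group that a mild base can later remove.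

Step 3
Reactants: 3 3-(methoxymethoxy)-5-methylphenyl N-(propan-2-yl)carbamate
Product: 7 3-(methoxymethoxy)-5-methyl-2-(trimethylsilyl)phenyl N-(propan-2-yl)carbamate, via N-silyl carbamate 4 (not isolated), via aryllithium 5 (not isolated), via N,C-disilyl carbamate 6 (not isolated)
Conditions: TBSOTf, TMEDA, Et2O, 0 °C → rt; n-BuLi (2 equiv), TMEDA, −78 °C; TMSCl, −78 °C → rt; aq citric acid work-up
Reagents that add atoms: chlorotrimethylsilane, C[Si](C)(C)Cl
Why: Directed ortho-metalation: after N-silylation in the flask the carbamate and the MOM ether jointly guide n-BuLi to C2, the only ring carbon flanked by both oxygens, the aryllithium is silylated by TMSCl at −78 °C before an anionic Fries shift can occur, and the labile N–Si bond is hydrolysed in the work-up.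

Step 4
Reactants: 7 3-(methoxymethoxy)-5-methyl-2-(trimethylsilyl)phenyl N-(propan-2-yl)carbamate
Product: 9 3-(methoxymethoxy)-5-methyl-2-(trimethylsilyl)phenyl trifluoromethanesulfonate, via ortho-silyl phenol 8 (not isolated)
Conditions: DBU, Et2NH, MeCN, 40 °C; then PhNTf2, rt
Reagents that add atoms: N-phenylbis(trifluoromethanesulfonimide), O=S(=O)(N(c1ccccc1)S(=O)(=O)C(F)(F)F)C(F)(F)F
Why: E1cB cleavage of the N-monosubstituted carbamate (DBU removes the N–H proton, the phenoxide departs and Et2NH captures the isocyanate as a urea) is followed in the same flask by O-triflation of the phenoxide with PhNTf2, so that the protodesilylation-prone ortho-silyl phenol is never handled.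

Step 5
Reactants: 10 2-hydroxy-5-methoxybenzaldehyde
Product: 11 3-bromo-2-hydroxy-5-methoxybenzaldehyde
Conditions: Br2, NaOAc, AcOH, rt
Reagents that add atoms: bromine, BrBr
Why: Electrophilic aromatic bromination is steered by the phenol to its only free ortho position, C3, because the para position carries the methoxy group and the other ring positions are deactivated by the formyl group.

Step 6
Reactants: 11 3-bromo-2-hydroxy-5-methoxybenzaldehyde
Product: 12 2,3-dihydroxy-5-methoxybenzaldehyde
Conditions: NaOH (aq), Cu powder (cat.), reflux, N2; then HCl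
Reagents that add atoms: sodium hydroxide, [Na+].[OH-]
Why: Copper-mediated Ullmann-type hydroxylation of an ortho-bromophenoxide in hot aqueous alkali is the classical way from bromo-hydroxybenzaldehydes to catechol aldehydes, the formyl group being shielded from Cannizzaro disproportionation by conjugation with the ortho-phenoxide and the catecholate being kept under N2.

Step 7
Reactants: 12 2,3-dihydroxy-5-methoxybenzaldehyde; 13 prenyl bromide (1-bromo-3-methylbut-2-ene)
Product: 15 2-hydroxy-5-methoxy-3-(3-methylbut-2-enyloxy)benzaldehyde, via disodium catecholate 14 (not isolated)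
Conditions: NaH (2.2 equiv), DMSO, rt; then 13 (1.0 equiv), rt; dil. HCl work-up
Reagents that add atoms: none
Why: Williamson etherification of the dianion: the 2-oxide is delocalised into the ortho-formyl group and chelated to sodium, so one equivalent of the allylic bromide should alkylate the more nucleophilic 3-oxide by SN2 substitution.

Step 8
Reactants: 15 2-hydroxy-5-methoxy-3-(3-methylbut-2-enyloxy)benzaldehyde
Product: 16 2-(hydroxymethyl)-4-methoxy-6-(3-methylbut-2-enyloxy)phenol
Conditions: NaBH4, MeOH, 0 °C; aq NH4Cl
Reagents that add atoms: none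
Why: Borohydride reduction of the aryl aldehyde gives the benzylic alcohol without touching the prenyl ether, and the near-neutral work-up avoids ortho-quinone methide formation from the salicyl alcohol.

Step 9
Reactants: 16 2-(hydroxymethyl)-4-methoxy-6-(3-methylbut-2-enyloxy)phenol
Product: 17 4-methoxy-2-(3-methylbut-2-enyloxy)-6-(triisopropylsilyloxymethyl)phenol
Conditions: TIPSCl (1.1 equiv), imidazole, CH2Cl2, 0 °C → rt
Reagents that add atoms: chlorotriisopropylsilane, CC(C)[Si](Cl)(C(C)C)C(C)C
Why: Chemoselective O-silylation: the bulky silyl chloride should react with the unhindered primary benzylic hydroxyl much faster than with the phenol, which is flanked by two ortho substituents and is not deprotonated by imidazole.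

Step 10
Reactants: 17 4-methoxy-2-(3-methylbut-2-enyloxy)-6-(triisopropylsilyloxymethyl)phenol; 9 3-(methoxymethoxy)-5-methyl-2-(trimethylsilyl)phenyl trifluoromethanesulfonate; 18 carbon dioxide
Product: 21 2-[4-methoxy-2-(3-methylbut-2-enyloxy)-6-(triisopropylsilyloxymethyl)phenoxy]-6-(methoxymethoxy)-4-methylbenzoic acid, via potassium phenoxide 19 (not isolated), via 3-(methoxymethoxy)-5-methylbenzyne 20 (not isolated)
Conditions: KH (1.05 equiv), THF, 0 °C; then KF, 18-crown-6, CO2 (1 atm), 9 (1.3 equiv) added slowly, 0 °C → rt; cold dil. HCl to pH 3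
Reagents that add atoms: none
Why: Proposed new method: fluoride attacks the silicon of 9 and triflate departs to give aryne 20, the proton-free phenoxide 19 adds to the aryne carbon meta to the MOM ether, and the aryl anion so formed, held between two oxygen substituents, is captured by CO2 as the carboxylate, so that the C6–O ether bond and the C1–carboxyl bond of ring A arise in one flask. The closest known reaction types are the three-component union of arynes, amines and CO2 to anthranilic acids and the addition of phenoxides to arynes with internal acyl capture (xanthones from salicylates). No ring is closed and no stereocentre is created. The step needs regioselective addition, which the inductively withdrawing 3-alkoxy group should secure by distorting the aryne so that the distal carbon is the more electrophilic one and the negative charge develops next to oxygen, helped by the lower steric demand at that carbon for a di-ortho-substituted nucleophile. It also needs carboxylation to outrun protonation, which the preformed potassium phenoxide, THF instead of an acidic solvent, a CO2-saturated solution and slow addition of 9 are meant to secure. The aryl carbonate that 19 forms reversibly with CO2 is a resting state and not a dead end, since it releases the more nucleophilic phenoxide again.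

Step 11
Reactants: 21 2-[4-methoxy-2-(3-methylbut-2-enyloxy)-6-(triisopropylsilyloxymethyl)phenoxy]-6-(methoxymethoxy)-4-methylbenzoic acid
Product: 22 methyl 2-[4-methoxy-2-(3-methylbut-2-enyloxy)-6-(triisopropylsilyloxymethyl)phenoxy]-6-(methoxymethoxy)-4-methylbenzoate
Conditions: MeI, K2CO3, DMF, rt
Reagents that add atoms: iodomethane, CI
Why: Carboxylate O-alkylation (SN2 at iodomethane) takes place at oxygen, away from the crowded carbonyl carbon, and so is indifferent to the two ortho substituents that would block a Fischer esterification.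

Step 12
Reactants: 22 methyl 2-[4-methoxy-2-(3-methylbut-2-enyloxy)-6-(triisopropylsilyloxymethyl)phenoxy]-6-(methoxymethoxy)-4-methylbenzoate
Product: 23 methyl 2-[2-(hydroxymethyl)-4-methoxy-6-(3-methylbut-2-enyloxy)phenoxy]-6-(methoxymethoxy)-4-methylbenzoate
Conditions: TBAF, AcOH (1:1), THF, rt
Reagents that add atoms: none
Why: Fluoride-induced cleavage of the Si–O bond frees the primary alcohol, and buffering with acetic acid keeps it protonated so that no alkoxide can attack the neighbouring methyl ester.

Step 13
Reactants: 23 methyl 2-[2-(hydroxymethyl)-4-methoxy-6-(3-methylbut-2-enyloxy)phenoxy]-6-(methoxymethoxy)-4-methylbenzoate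
Product: 24 methyl 2-hydroxy-6-[2-(hydroxymethyl)-4-methoxy-6-(3-methylbut-2-enyloxy)phenoxy]-4-methylbenzoate (target)
Conditions: HCl (0.5 M in MeOH, cat.), 0 °C → rt; NaHCO3 quench
Reagents that add atoms: none
Why: Acid-catalysed acetal methanolysis: the MOM acetal oxygen is far more basic than an aryl ether oxygen, so dilute HCl in methanol should release the phenol through the oxocarbenium ion under conditions too mild to ionise the prenyl ether or the benzylic alcohol.

Compound list
1 | orcinol (5-methylbenzene-1,3-diol) | Cc1cc(O)cc(O)c1 | starting material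
2 | 3-(methoxymethoxy)-5-methylphenol | COCOc1cc(C)cc(O)c1 | intermediate
3 | 3-(methoxymethoxy)-5-methylphenyl N-(propan-2-yl)carbamate | COCOc1cc(C)cc(OC(=O)NC(C)C)c1 | intermediate
4 | 3-(methoxymethoxy)-5-methylphenyl N-[tert-butyl(dimethyl)silyl]-N-(propan-2-yl)carbamate (N-silyl carbamate) | COCOc1cc(C)cc(OC(=O)N(C(C)C)[Si](C)(C)C(C)(C)C)c1 | intermediate
5 | [2-({[tert-butyl(dimethyl)silyl](propan-2-yl)carbamoyl}oxy)-6-(methoxymethoxy)-4-methylphenyl]lithium (aryllithium) | COCOc1cc(C)cc(OC(=O)N(C(C)C)[Si](C)(C)C(C)(C)C)c1[Li] | intermediate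
6 | 3-(methoxymethoxy)-5-methyl-2-(trimethylsilyl)phenyl N-[tert-butyl(dimethyl)silyl]-N-(propan-2-yl)carbamate (N,C-disilyl carbamate) | COCOc1cc(C)cc(OC(=O)N(C(C)C)[Si](C)(C)C(C)(C)C)c1[Si](C)(C)C | intermediate
7 | 3-(methoxymethoxy)-5-methyl-2-(trimethylsilyl)phenyl N-(propan-2-yl)carbamate | COCOc1cc(C)cc(OC(=O)NC(C)C)c1[Si](C)(C)C | intermediate
8 | 3-(methoxymethoxy)-5-methyl-2-(trimethylsilyl)phenol (ortho-silyl phenol, present as its DBU salt) | COCOc1cc(C)cc(O)c1[Si](C)(C)C | intermediate
9 | 3-(methoxymethoxy)-5-methyl-2-(trimethylsilyl)phenyl trifluoromethanesulfonate | COCOc1cc(C)cc(OS(=O)(=O)C(F)(F)F)c1[Si](C)(C)C | intermediate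
10 | 2-hydroxy-5-methoxybenzaldehyde | COc1ccc(O)c(C=O)c1 | starting material
11 | 3-bromo-2-hydroxy-5-methoxybenzaldehyde | COc1cc(Br)c(O)c(C=O)c1 | intermediate
12 | 2,3-dihydroxy-5-methoxybenzaldehyde | COc1cc(O)c(O)c(C=O)c1 | intermediate
13 | prenyl bromide (1-bromo-3-methylbut-2-ene) | CC(C)=CCBr | starting material
14 | disodium 3-formyl-5-methoxybenzene-1,2-diolate (disodium catecholate) | [Na+].[Na+].COc1cc([O-])c([O-])c(C=O)c1 | intermediate
15 | 2-hydroxy-5-methoxy-3-(3-methylbut-2-enyloxy)benzaldehyde | COc1cc(OCC=C(C)C)c(O)c(C=O)c1 | intermediate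
16 | 2-(hydroxymethyl)-4-methoxy-6-(3-methylbut-2-enyloxy)phenol | COc1cc(CO)c(O)c(OCC=C(C)C)c1 | intermediate
17 | 4-methoxy-2-(3-methylbut-2-enyloxy)-6-(triisopropylsilyloxymethyl)phenol | COc1cc(CO[Si](C(C)C)(C(C)C)C(C)C)c(O)c(OCC=C(C)C)c1 | intermediate
18 | carbon dioxide | O=C=O | starting material
19 | potassium 4-methoxy-2-(3-methylbut-2-enyloxy)-6-(triisopropylsilyloxymethyl)phenolate (potassium phenoxide) | [K+].COc1cc(CO[Si](C(C)C)(C(C)C)C(C)C)c([O-])c(OCC=C(C)C)c1 | intermediate
20 | 3-(methoxymethoxy)-5-methylbenzyne | COCOC1=CC(C)=CC#C1 | intermediate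
21 | 2-[4-methoxy-2-(3-methylbut-2-enyloxy)-6-(triisopropylsilyloxymethyl)phenoxy]-6-(methoxymethoxy)-4-methylbenzoic acid | OC(=O)c1c(OCOC)cc(C)cc1Oc1c(CO[Si](C(C)C)(C(C)C)C(C)C)cc(OC)cc1OCC=C(C)C | intermediate
22 | methyl 2-[4-methoxy-2-(3-methylbut-2-enyloxy)-6-(triisopropylsilyloxymethyl)phenoxy]-6-(methoxymethoxy)-4-methylbenzoate | COC(=O)c1c(OCOC)cc(C)cc1Oc1c(CO[Si](C(C)C)(C(C)C)C(C)C)cc(OC)cc1OCC=C(C)C | intermediate
23 | methyl 2-[2-(hydroxymethyl)-4-methoxy-6-(3-methylbut-2-enyloxy)phenoxy]-6-(methoxymethoxy)-4-methylbenzoate | COC(=O)c1c(OCOC)cc(C)cc1Oc1c(CO)cc(OC)cc1OCC=C(C)C | intermediate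
24 | methyl 2-hydroxy-6-[2-(hydroxymethyl)-4-methoxy-6-(3-methylbut-2-enyloxy)phenoxy]-4-methylbenzoate | COC(=O)c1c(O)cc(C)cc1Oc1c(CO)cc(OC)cc1OCC=C(C)C | target

Total step count: 13.
Longest linear sequence: 9 steps (steps 5 to 13, from 10 to 24); the ring A branch (steps 1 to 4) joins at step 10.

Steps most likely to fail

Step 10 (Proposed new method). The aryl anion may be protonated before CO2 reaches it, or the phenoxide may be held back as its carbonate so that addition to the aryne becomes slow. The fallback sets out from 17 and 9 and comes back at 21, using known chemistry only. Phenol 17 would be O-arylated with the aryne from 9 under ordinary protic conditions (CsF, MeCN, rt), where the same meta-selective addition is followed by protonation, to give {[5-methoxy-2-[3-(methoxymethoxy)-5-methylphenoxy]-3-(3-methylbut-2-enyloxy)phenyl]methoxy}tri(propan-2-yl)silane F1. Directed ortho-lithiation of this diaryl ether (n-BuLi, TMEDA, THF, −78 → −20 °C) should take place at the ring A carbon between the chelating MOM ether and the aryloxy oxygen and give {2-[4-methoxy-2-(3-methylbut-2-enyloxy)-6-(triisopropylsilyloxymethyl)phenoxy]-6-(methoxymethoxy)-4-methylphenyl}lithium F2. Quenching with CO2 and acidifying to pH 3 would then deliver acid 21.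

Step 13. Acid may ionise the prenyl ether to the allyl cation and so strip the prenyl group while the MOM acetal is being cleaved. The fallback sets out from 22 and comes back at 24; it reverses the order of the two deprotections and replaces hydrolysis by silyl transfer. With TMSOTf and 2,2′-bipyridyl in CH2Cl2 at 0 °C the MOM acetal of 22 should be exchanged for a silyl ether, giving methyl 2-[4-methoxy-2-(3-methylbut-2-enyloxy)-6-(triisopropylsilyloxymethyl)phenoxy]-4-methyl-6-(trimethylsilyloxy)benzoate F3. Water in the work-up would convert this into methyl 2-hydroxy-6-[4-methoxy-2-(3-methylbut-2-enyloxy)-6-(triisopropylsilyloxymethyl)phenoxy]-4-methylbenzoate F4. Buffered TBAF/AcOH in THF would finally remove the TIPS group and give 24 without any Brønsted acid step.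

Step 6. Substitution of bromide may stay incomplete, or the electron-rich catecholate may be degraded oxidatively during long heating in alkali. The fallback sets out from 11 and comes back at 12, replacing the copper-mediated substitution by borylation and oxidation. Protection of the phenol (MOMCl, i-Pr2NEt, CH2Cl2) would give 3-bromo-5-methoxy-2-(methoxymethoxy)benzaldehyde F5. Miyaura borylation (B2pin2, Pd(dppf)Cl2, KOAc, dioxane, 80 °C) would give 5-methoxy-2-(methoxymethoxy)-3-(4,4,5,5-tetramethyl-1,3,2-dioxaborolan-2-yl)benzaldehyde F6. Oxidation of the C–B bond (NaBO3·4H2O, THF/H2O, rt) would give 3-hydroxy-5-methoxy-2-(methoxymethoxy)benzaldehyde F7. Since no prenyl group is present yet, HCl in MeOH can safely remove the MOM group and return catechol 12.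

Further compounds
F1 | step 10 | {[5-methoxy-2-[3-(methoxymethoxy)-5-methylphenoxy]-3-(3-methylbut-2-enyloxy)phenyl]methoxy}tri(propan-2-yl)silane | COCOc1cc(C)cc(Oc2c(CO[Si](C(C)C)(C(C)C)C(C)C)cc(OC)cc2OCC=C(C)C)c1
F2 | step 10 | {2-[4-methoxy-2-(3-methylbut-2-enyloxy)-6-(triisopropylsilyloxymethyl)phenoxy]-6-(methoxymethoxy)-4-methylphenyl}lithium | [Li]c1c(OCOC)cc(C)cc1Oc1c(CO[Si](C(C)C)(C(C)C)C(C)C)cc(OC)cc1OCC=C(C)C
F3 | step 13 | methyl 2-[4-methoxy-2-(3-methylbut-2-enyloxy)-6-(triisopropylsilyloxymethyl)phenoxy]-4-methyl-6-(trimethylsilyloxy)benzoate | COC(=O)c1c(O[Si](C)(C)C)cc(C)cc1Oc1c(CO[Si](C(C)C)(C(C)C)C(C)C)cc(OC)cc1OCC=C(C)C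
F4 | step 13 | methyl 2-hydroxy-6-[4-methoxy-2-(3-methylbut-2-enyloxy)-6-(triisopropylsilyloxymethyl)phenoxy]-4-methylbenzoate | COC(=O)c1c(O)cc(C)cc1Oc1c(CO[Si](C(C)C)(C(C)C)C(C)C)cc(OC)cc1OCC=C(C)C
F5 | step 6 | 3-bromo-5-methoxy-2-(methoxymethoxy)benzaldehyde | COCOc1c(Br)cc(OC)cc1C=O
F6 | step 6 | 5-methoxy-2-(methoxymethoxy)-3-(4,4,5,5-tetramethyl-1,3,2-dioxaborolan-2-yl)benzaldehyde | COCOc1c(B2OC(C)(C)C(C)(C)O2)cc(OC)cc1C=O
F7 | step 6 | 3-hydroxy-5-methoxy-2-(methoxymethoxy)benzaldehyde | COCOc1c(O)cc(OC)cc1C=O
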